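A closed flask keeps its material, and at 2.50 h the ochre run already reads 99.7% of the charge as isomer of the product plus target, with later readings level within the scatter, so I treat the question at late times as a split of the charge.

| flask | solid substrate | other conformer | remark | time |
|---|---|---|---|---|
| red | 14 mM | 2.5 mM | run made earlier |  |
| ochre | 22 mM | 2.5 mM | run made earlier |  |
| flask | 10 mM | 2.50 mM |  | 25 h |

| run | time / h | isomer of the product / % | target / % |
|---|---|---|---|
| red | 6.00 | 50.3 | 50.4 |
| red | 12.0 | 50.2 | 50.5 |
| red | 20.0 | 49.9 | 50.4 |
| red | 25.0 | 49.9 | 50.0 |
| red | 30.0 | 50.1 | 50.4 |
| ochre | 2.50 | 46.8 | 52.9 |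
| ochre | 8.00 | 47.4 | 52.2 |
| ochre | 15.0 | 47.4 | 52.2 |
| ochre | 20.0 | 47.0 | 52.5 |
| ochre | 30.0 | 47.3 | 53.2 |

(scatter of a reading: 0.3 percentage points)

- ratio of isomer of the product to target at 1.0 min
- ratio of isomer of the product to target at 25 h

- as a solid, counted per litre of solution: solid substrate
- the earlier runs were read with a standard deviation of 0.3 percentage points
- at the start none of the solid substrate is in solution

Averaging the isomer readings of each run gives 8.26 mM in the red run and 11.6 mM in the ochre run. The solid share, the part of each further millimole of solid substrate that ends as isomer of the product (its selectivity), therefore reads 41.2%. Taken back to no solid, this line leaves 2.50 mM of isomer, about the same as the 2.5 mM of other conformer charged, so I credit that amount to the conformer.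

In the flask, my curve starts with no target and an unbounded ratio, then falls steeply as solid reacts, each portion adding its share to the isomer and the rest to target. It runs into its level when the 10 mM of solid has reacted, with 6.62 mM of isomer and 5.88 mM of target, a ratio of 1.12. Isomer stays more than target, so this curve has no crossing. The readings begin at 2.50 h, far later than 1.0 min, so for the early time I commit only to a ratio above that level.

The forecast gives 5 at 1.0 min and 1.13 at 25 h, slightly above my level, and says of the early value “its size is only a rough guess”.

The flask gives 5.68 at 1.0 min and 1.10 at 25 h, with isomer of the product at 52.3% after 2.50 h and 52.3% after 250 h, so both forecast values stand within their margins.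

    starting material ⇌ other conformer (K = 0.570, k = 0.0500 s⁻¹)
    starting material → target (k = 0.0620 s⁻¹)
    solid substrate ⇌ starting material, rate k3*(cs3 - [starting material]) while solid is left; crystals form when [starting material] > cs3 (solubility = 4.00 mM, k = 0.00260 s⁻¹)
    other conformer → isomer of the product (k = 0.740 s⁻¹)

With the other conformer held at 2.50 mM and the time at 25 h, isomer and target hold the same at 1.35 times the flask's solid, 13.5 mM. The neighbour charged with 25 mM of solid substrate lies past it, and the solid share gives it a ratio of 0.871. That neighbour gives 0.873, with target in front at 53.4%.

Readings and results are calculated with constants of no real substance; scatter was added.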